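The target is a β-hydroxy ketone: a heptan-3-one chain whose C1 carries the 4-hydroxy-3,5-dimethoxyphenyl ring and whose C7 carries the 4-hydroxy-3-methoxyphenyl ring, with an (R)-carbinol at C5. Everything rests on forming C3–C4, exploiting the 1,3-relation between the C5 oxygen and the C3 carbonyl. The O–C5–C4 unit is a chlorohydrin from (R)-epichlorohydrin; reductive lithiation turns its CH2Cl carbon into a nucleophile, a C4-lithio C5-lithium alkoxide needing no protecting group, which is acylated by a cinnamoyl Weinreb amide carrying C1–C3 and the dimethoxyphenyl ring. One operation thus delivers the whole skeleton with free C5 hydroxyl and C3 ketone; hydrogenation then removes C1=C2 and both benzyl ethers.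

Key step: step 3

Remark: compounds 1, 2, 5 and 6 are taken as catalogue chemicals, and lithium naphthalenide is used as a separately prepared, titrated THF solution.

Step 1
Reactants: 1 4-(benzyloxy)-3-methoxybenzyl chloride; 2 (R)-epichlorohydrin
Product: 4 (R)-4-[4-(benzyloxy)-3-methoxyphenyl]-1-chlorobutan-2-ol, via benzylic Grignard reagent 3 (not isolated)
Conditions: Mg, THF, 0 °C; then 2, CuI (10 mol %), THF, −40 to −20 °C; cold 1 M HCl
Reagents that add atoms: none
Why: Copper-catalysed Grignard opening of an epoxide should occur at the unsubstituted ring carbon of 2 rather than at CH2Cl, so no bond to the stereocentre is touched and the (R) centre of 2 becomes C5 of the target.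

Step 2
Reactants: 5 4-(benzyloxy)-3,5-dimethoxybenzaldehyde; 6 diethyl {2-[methoxy(methyl)amino]-2-oxoethyl}phosphonate
Product: 8 (E)-3-[4-(benzyloxy)-3,5-dimethoxyphenyl]-N-methoxy-N-methylprop-2-enamide, via sodium phosphonate carbanion 7 (not isolated)
Conditions: NaH, THF, 0 °C to rt
Reagents that add atoms: none
Why: Horner–Wadsworth–Emmons olefination of a non-enolisable aryl aldehyde with a stabilised phosphonate should give the (E)-cinnamoyl Weinreb amide.

Step 3
Reactants: 4 (R)-4-[4-(benzyloxy)-3-methoxyphenyl]-1-chlorobutan-2-ol; 8 (E)-3-[4-(benzyloxy)-3,5-dimethoxyphenyl]-N-methoxy-N-methylprop-2-enamide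
Product: 12 (1E,5R)-1-[4-(benzyloxy)-3,5-dimethoxyphenyl]-7-[4-(benzyloxy)-3-methoxyphenyl]-5-hydroxyhept-1-en-3-one, via lithium alkoxide 9 (not isolated), via C-lithio lithium alkoxide 10 (not isolated), via tetrahedral dilithio adduct 11 (not isolated)
Conditions: n-BuLi (1 equiv), THF, −78 °C; LiC10H8 (2 equiv), THF, −78 °C; then 8, −78 °C; AcOH/THF, −78 °C
Reagents that add atoms: none
Why: n-BuLi first converts the hydroxyl into lithium alkoxide 9, then two single-electron transfers from naphthalenide cleave the C–Cl bond to give primary alkyllithium 10, whose β-oxygen is already an alkoxide and therefore a very poor leaving group, so loss of lithium oxide should be slow at −78 °C; 10 adds 1,2 to Weinreb amide 8, and the N-methoxy-chelated adduct 11 should survive until the acidic quench, which excludes double addition and releases the ketone only on work-up. The closest known reaction types are the reductive lithiation of chlorohydrins to β-oxido organolithium reagents and the Weinreb ketone synthesis. No ring is closed. No new stereocentre is formed: C5 keeps the configuration brought in by (R)-epichlorohydrin because none of its bonds is touched. The step needs C–Cl reduction in preference to cleavage of the aryl benzyl ether of 9, secured by the low temperature and by adding exactly two equivalents of the radical anion before 8 is introduced, and 1,2- rather than 1,4-addition to the cinnamoyl unit, secured by the hard alkyllithium and the chelating amide.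

Step 4
Reactants: 12 (1E,5R)-1-[4-(benzyloxy)-3,5-dimethoxyphenyl]-7-[4-(benzyloxy)-3-methoxyphenyl]-5-hydroxyhept-1-en-3-one
Product: 14 (R)-5-hydroxy-1-(4-hydroxy-3,5-dimethoxyphenyl)-7-(4-hydroxy-3-methoxyphenyl)heptan-3-one, via saturated bis(benzyl ether) 13 (not isolated)
Conditions: H2 (1 atm), 10% Pd/C, EtOAc/EtOH, rt
Reagents that add atoms: none
Why: Heterogeneous catalytic hydrogenation should saturate the conjugated C1=C2 bond and hydrogenolyse both aryl benzyl ethers, while the dialkyl ketone, the non-benzylic secondary alcohol and the C5 stereocentre are inert under these conditions.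

Compound list
1 | 4-(benzyloxy)-3-methoxybenzyl chloride | COc1cc(CCl)ccc1OCc1ccccc1 | starting material
2 | (R)-epichlorohydrin, (R)-2-(chloromethyl)oxirane | ClC[C@H]1CO1 | starting material
3 | [4-(benzyloxy)-3-methoxybenzyl]magnesium chloride | COc1cc(C[Mg]Cl)ccc1OCc1ccccc1 | intermediate
4 | (R)-4-[4-(benzyloxy)-3-methoxyphenyl]-1-chlorobutan-2-ol | COc1cc(CC[C@@H](O)CCl)ccc1OCc1ccccc1 | intermediate
5 | 4-(benzyloxy)-3,5-dimethoxybenzaldehyde | COc1cc(C=O)cc(OC)c1OCc1ccccc1 | starting material
6 | diethyl {2-[methoxy(methyl)amino]-2-oxoethyl}phosphonate | CCOP(=O)(OCC)CC(=O)N(C)OC | starting material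
7 | sodium salt of the α-carbanion of phosphonate 6 | CCOP(=O)(OCC)[CH-]C(=O)N(C)OC.[Na+] | intermediate
8 | (E)-3-[4-(benzyloxy)-3,5-dimethoxyphenyl]-N-methoxy-N-methylprop-2-enamide | COc1cc(/C=C/C(=O)N(C)OC)cc(OC)c1OCc1ccccc1 | intermediate
9 | lithium (R)-4-[4-(benzyloxy)-3-methoxyphenyl]-1-chlorobutan-2-olate | COc1cc(CC[C@@H](O[Li])CCl)ccc1OCc1ccccc1 | intermediate
10 | lithium 4-[4-(benzyloxy)-3-methoxyphenyl]-1-lithiobutan-2-olate, same spatial arrangement at the carbinol carbon as in 4 (formally (S), because CH2Li ranks below the arylethyl chain) | COc1cc(CC[C@@H](O[Li])C[Li])ccc1OCc1ccccc1 | intermediate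
11 | dilithium (1E,5R)-1-[4-(benzyloxy)-3,5-dimethoxyphenyl]-7-[4-(benzyloxy)-3-methoxyphenyl]-3-[methoxy(methyl)amino]hept-1-ene-3,5-diolate, mixture of epimers at C3 | COc1cc(CC[C@@H](O[Li])CC(O[Li])(N(C)OC)/C=C/c2cc(OC)c(OCc3ccccc3)c(OC)c2)ccc1OCc1ccccc1 | intermediate
12 | (1E,5R)-1-[4-(benzyloxy)-3,5-dimethoxyphenyl]-7-[4-(benzyloxy)-3-methoxyphenyl]-5-hydroxyhept-1-en-3-one | COc1cc(CC[C@@H](O)CC(=O)/C=C/c2cc(OC)c(OCc3ccccc3)c(OC)c2)ccc1OCc1ccccc1 | intermediate
13 | (R)-1-[4-(benzyloxy)-3,5-dimethoxyphenyl]-7-[4-(benzyloxy)-3-methoxyphenyl]-5-hydroxyheptan-3-one | COc1cc(CC[C@@H](O)CC(=O)CCc2cc(OC)c(OCc3ccccc3)c(OC)c2)ccc1OCc1ccccc1 | intermediate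
14 | (R)-5-hydroxy-1-(4-hydroxy-3,5-dimethoxyphenyl)-7-(4-hydroxy-3-methoxyphenyl)heptan-3-one | COc1cc(CC[C@@H](O)CC(=O)CCc2cc(OC)c(O)c(OC)c2)ccc1O | target

Total step count: 4. Longest linear sequence: 3 (steps 1, 3, 4).

Steps most likely to fail

Step 3 (key step). What may go wrong: electron transfer from the radical anion to the aryl benzyl ether of 9 (debenzylation) may compete with C–Cl cleavage, or 10 may lose lithium oxide to give the terminal alkene before it is acylated. The fallback forms the same C3–C4 bond with reversed polarity (acyl-anion umpolung at C3); it sets out from 4 and 5 and comes back at 12. Chlorohydrin 4 is closed with K2CO3 in MeOH to (R)-2-{2-[4-(benzyloxy)-3-methoxyphenyl]ethyl}oxirane F1. Aldehyde 5 is homologated by Wittig reaction with Ph3P=CHCHO to (E)-3-[4-(benzyloxy)-3,5-dimethoxyphenyl]prop-2-enal F2, which with propane-1,3-dithiol and BF3·OEt2 should give 2-{(E)-2-[4-(benzyloxy)-3,5-dimethoxyphenyl]ethenyl}-1,3-dithiane F3. Lithiation of F3 (n-BuLi, THF, −78 °C) and opening of F1 at its CH2 carbon, by attack through the dithiane carbon of the allylic anion (Corey–Seebach alkylation), should give (R)-4-[4-(benzyloxy)-3-methoxyphenyl]-1-(2-{(E)-2-[4-(benzyloxy)-3,5-dimethoxyphenyl]ethenyl}-1,3-dithian-2-yl)butan-2-ol F4. Dithiane hydrolysis with MeI and CaCO3 in aqueous MeCN then gives enone 12, and step 4 follows unchanged.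

Step 1. What may go wrong: Wurtz homocoupling while the electron-rich benzylic Grignard reagent forms, or closure of the magnesium chlorohydrin alkoxide to the epoxide followed by a second Grignard addition. The fallback avoids a benzylic organometallic and sets the stereocentre by resolution instead of from the chiral pool; it sets out from 1 and comes back at 4. Chloride 1 is coupled with allylmagnesium chloride to 1-(benzyloxy)-4-(but-3-en-1-yl)-2-methoxybenzene F5. Epoxidation with mCPBA gives racemic 2-{2-[4-(benzyloxy)-3-methoxyphenyl]ethyl}oxirane F6. Hydrolytic kinetic resolution with (R,R)-(salen)Co(III)OAc and 0.55 equiv of water should leave the (R)-epoxide F1. Opening of F1 at its terminal carbon with LiCl/AcOH in THF returns chlorohydrin 4.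

Step 4. What may go wrong: hydrogenolysis stalling at partly benzylated stages, slow over-reduction of the ketone on prolonged exposure, or oxa-Michael cyclisation of the β-hydroxy enone on the catalyst before the alkene is saturated. The fallback separates the two events and replaces hydrogenolysis; it sets out from 12 and comes back at 14. Conjugate reduction of 12 with the phosphine-stabilised copper hydride [(Ph3P)CuH]6 in wet benzene should give the saturated ketone 13, now isolated. The two aryl benzyl ethers are then cleaved with BCl3 and pentamethylbenzene in CH2Cl2 at −78 °C to give 14.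

Further compounds
F1 | step 3 | (R)-2-{2-[4-(benzyloxy)-3-methoxyphenyl]ethyl}oxirane | COc1cc(CC[C@@H]2CO2)ccc1OCc1ccccc1
F2 | step 3 | (E)-3-[4-(benzyloxy)-3,5-dimethoxyphenyl]prop-2-enal | COc1cc(/C=C/C=O)cc(OC)c1OCc1ccccc1
F3 | step 3 | 2-{(E)-2-[4-(benzyloxy)-3,5-dimethoxyphenyl]ethenyl}-1,3-dithiane | COc1cc(/C=C/C2SCCCS2)cc(OC)c1OCc1ccccc1
F4 | step 3 | (R)-4-[4-(benzyloxy)-3-methoxyphenyl]-1-(2-{(E)-2-[4-(benzyloxy)-3,5-dimethoxyphenyl]ethenyl}-1,3-dithian-2-yl)butan-2-ol | COc1cc(CC[C@@H](O)CC2(/C=C/c3cc(OC)c(OCc4ccccc4)c(OC)c3)SCCCS2)ccc1OCc1ccccc1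
F5 | step 1 | 1-(benzyloxy)-4-(but-3-en-1-yl)-2-methoxybenzene | COc1cc(CCC=C)ccc1OCc1ccccc1
F6 | step 1 | rac-2-{2-[4-(benzyloxy)-3-methoxyphenyl]ethyl}oxirane | COc1cc(CCC2CO2)ccc1OCc1ccccc1
F0 | step 4 | none | none
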